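**Retrosynthetic overview**

1. Locants used here: ring C1 (C=O), C2 (Me) and C3 (ring oxirane), C4, C5 (side chain), C6 (ester O); chain C8 (oxirane carbon on C5), C9 (C=O), C10=C11, C12 (carbinol). The carbocycle is bought: (S)-carvone 1 supplies all seven ring carbons; its isopropenyl group steers the C2–C3 epoxidation and is then cut off, so the C5 stereocentre is erased and rewritten.
2. Key disconnection C5–C8: Claisen [3,3] shift of an allenyl group from O1 to C5. It is possible because, once C1=O is reduced, C5 is the far end of the allylic array O–C1–C6=C5 in the six-membered ring, and because the C2–C3 oxirane next to C1 sets the C1–O bond cis to itself, so C8 can only land on C5 on the oxirane face.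
3. The shift leaves C8 as the sp2 carbon of a 2-substituted allyl alcohol (C8 oxirane by Sharpless epoxidation, reagent control) and moves the ring alkene to C1=C6, where OsO4 brings in O1 and O6.
4. C9–C10: a temporary γ-lactone between O6 and C9 is opened by the C10–C12 alkenyllithium; the O6 isovalerate and the C1 ketone are made last.
5. Ring order: carbocycle (from 1) → C2–C3 oxirane → C8 oxirane → γ-lactone (temporary, opened again).

Key step: step 5

Remark (assumption on the chemistry): hydride (step 3) and osmium tetroxide (step 7) are taken to attack anti to the neighbouring oxirane oxygen, as is usual for 2,3-epoxy ketones and for alkenes with an allylic C–O bond; intermediates 5–11 carry an allylic or vinylic oxirane and are to be handled under neutral or buffered conditions.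

**Route**

Step 1
Reactants: 1 (S)-(+)-carvone
Product: 2 (1S,4S,6S)-1-methyl-4-(prop-1-en-2-yl)-7-oxabicyclo[4.1.0]heptan-2-one
Conditions: 35 % H2O2, NaOH (cat.), MeOH, 0 °C
Reagents that add atoms: hydrogen peroxide, OO
Why: Weitz–Scheffer nucleophilic epoxidation of the enone, in which hydroperoxide adds axially at C3 anti to the equatorial isopropenyl group on C5, should set both oxirane carbons (oxirane trans to isopropenyl) while the isolated 1,1-disubstituted alkene stays inert.

Step 2
Reactants: 2 (1S,4S,6S)-1-methyl-4-(prop-1-en-2-yl)-7-oxabicyclo[4.1.0]heptan-2-one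
Product: 4 (1S,6S)-1-methyl-7-oxabicyclo[4.1.0]hept-3-en-2-one, via methoxy hydroperoxide 3 (not isolated)
Conditions: O3, MeOH/CH2Cl2, −78 °C; then FeSO4·7H2O, Cu(OAc)2·H2O, −20 °C → rt
Reagents that add atoms: none
Why: Criegee ozonolysis in methanol stops at the α-methoxy hydroperoxide, whose Fe(II)-induced O–O cleavage and β-scission expel methyl acetate and leave a C5 radical that Cu(II) oxidises to the alkene conjugated with the ketone (dealkenylative dehydrogenation); no stereocentre is formed, C5 is erased on purpose and the oxirane carbons are untouched.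

Step 3
Reactants: 4 (1S,6S)-1-methyl-7-oxabicyclo[4.1.0]hept-3-en-2-one
Product: 5 cis-epoxy alcohol, 1-methyl-7-oxabicyclo[4.1.0]hept-3-en-2-ol with the 2-OH on the oxirane face
Conditions: NaBH4, CeCl3·7H2O, MeOH, −78 °C
Reagents that add atoms: none
Why: Luche 1,2-reduction, in which hydride should add to the carbonyl from the face opposite the adjacent oxirane oxygen (Felkin–Anh, anti to the α C–O bond), places the new C1 hydroxyl cis to the oxirane.

Step 4
Reactants: 5 cis-epoxy alcohol; 6 propargyl bromide
Product: 7 propargyl ether, 1-methyl-2-(prop-2-yn-1-yloxy)-7-oxabicyclo[4.1.0]hept-3-ene (ether O on the oxirane face)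
Conditions: NaH, THF, 0 °C; then 6, Bu4NI (cat.), 0 °C → rt
Reagents that add atoms: none
Why: Williamson etherification with the reactive propargylic bromide leaves the C1 stereocentre untouched, and the alkoxide, being cis to the oxirane, has no backside access for a Payne migration.

Step 5
Reactants: 7 propargyl ether
Product: 10 allylic alcohol, 2-(1-methyl-7-oxabicyclo[4.1.0]hept-2-en-4-yl)prop-2-en-1-ol (C4 substituent on the oxirane face), via allenyl ether 8 (not isolated), via enal 9 (not isolated)
Conditions: KOtBu (0.3 equiv), THF, 0 °C → rt; AcOH (0.3 equiv); PhMe, 80 °C; then MeOH, CeCl3·7H2O, NaBH4, −20 °C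
Reagents that add atoms: none
Why: Catalytic tert-butoxide moves the propargyl ether into the 1-alkoxyallene (1,3-prototropic shift), which on heating should undergo a Claisen [3,3] rearrangement through a six-membered transition state made of O–C1–C6=C5 of the ring and O–CH=C of the allene, so that the central allene carbon (the future C8) bonds to C5 while C1–O breaks and the ring alkene moves to C1=C6. The closest known reaction type is the tandem isomerisation/Claisen rearrangement of allyl propargyl ethers to 2-methylene-4-pentenals, here followed by a Luche 1,2-reduction in the same flask. No ring is closed. The one new stereocentre, C5, is controlled by the C1–O stereocentre: within the ring the shift can only be suprafacial, so C8 arrives on the face that carried the ether oxygen, which step 3 placed on the face of the C2–C3 oxirane. The selectivity needed is therefore delivery cis to the oxirane, the opposite of what steric approach control on an epoxy enone would give, and the substrate secures it by its cis O1/oxirane relationship, while C8 becomes sp2 so that no chair/boat question arises. The aldehyde is reduced at once because its C5–H is doubly allylic and would otherwise let the exocyclic double bond migrate.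

Step 6
Reactants: 10 allylic alcohol
Product: 11 epoxy alcohol, [(2S)-2-(1-methyl-7-oxabicyclo[4.1.0]hept-2-en-4-yl)oxiran-2-yl]methanol
Conditions: Ti(OiPr)4 (10 mol %), L-(+)-DIPT (12 mol %), TBHP, 4 Å MS, CH2Cl2, −20 °C
Reagents that add atoms: tert-butyl hydroperoxide, CC(C)(C)OO
Why: Katsuki–Sharpless asymmetric epoxidation needs the allylic hydroxyl and should therefore leave the ring alkene alone, and with L-(+)-tartrate the oxygen is delivered to the face of the 2-substituted allyl alcohol that gives the (S)-oxirane carbon (same face sense as (S)-2-methylglycidol from methallyl alcohol), which is the arrangement of C8 in the target (reagent control).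

Step 7
Reactants: 11 epoxy alcohol
Product: 12 triol, 4-[(2S)-2-(hydroxymethyl)oxiran-2-yl]-1-methyl-7-oxabicyclo[4.1.0]heptane-2,3-diol (2-OH and 3-OH trans to the ring oxirane oxygen, C4 substituent cis to it)
Conditions: OsO4 (2 mol %), NMO, acetone/H2O, rt
Reagents that add atoms: N-methylmorpholine N-oxide, C[N+]1([O-])CCOCC1; water, O
Why: catalytic osmium tetroxide cis-dihydroxylation of the only alkene should occur on the C1=C6 face opposite both the allylic oxirane oxygen and the C5 substituent, which sets the C6 oxygen trans to the side chain and to the oxirane (the C1 centre is removed again in step 12).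

Step 8
Reactants: 12 triol
Product: 15 spiro-epoxy γ-lactone (C9 lactonised onto O6, trans-fused, C1–OH free), via hydroxy aldehyde 13 (not isolated), via lactol 14 (not isolated)
Conditions: TEMPO (10 mol %), KBr (10 mol %), NaOCl, CH2Cl2/aq. NaHCO3, 0 °C
Reagents that add atoms: none
Why: oxoammonium (TEMPO/hypochlorite) oxidation is fastest at the primary alcohol, the aldehyde is trapped by the C6 hydroxyl as a five-membered lactol and this is oxidised on to the γ-lactone, while the axial, neopentylic C1 hydroxyl reacts slowly; no stereocentre changes, and the lactone both masks O6 and turns C9 into an acyl donor.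

Step 9
Reactants: 16 2-methylbut-3-yn-2-ol
Product: 17 (E)-2-methyl-4-(tributylstannyl)but-3-en-2-ol
Conditions: Bu3SnH, PdCl2(PPh3)2 (1 mol %), THF, 0 °C → rt
Reagents that add atoms: tributyltin hydride, CCCC[SnH](CCCC)CCCC
Why: palladium-catalysed syn-hydrostannation of the terminal alkyne, with tin going to the terminal carbon away from the tertiary carbinol, should give the E-alkenylstannane.

Step 10
Reactants: 15 spiro-epoxy γ-lactone; 17 (E)-2-methyl-4-(tributylstannyl)but-3-en-2-ol
Product: 19 enone diol, (E)-1-[(2R)-2-(2,3-dihydroxy-1-methyl-7-oxabicyclo[4.1.0]heptan-4-yl)oxiran-2-yl]-4-hydroxy-4-methylpent-2-en-1-one, via dilithio alkenyl alkoxide 18 (not isolated)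
Conditions: 17 (3 equiv), n-BuLi (6 equiv), THF, −78 → −40 °C; then 15, −78 °C; aq. NH4Cl
Reagents that add atoms: none
Why: tin–lithium exchange with retention of the E geometry is followed by addition of the alkenyllithium to the lactone carbonyl (acyl substitution), where one equivalent deprotonates the C1 hydroxyl, the adduct should stay tetrahedral at −78 °C so that only one alkenyl group enters, and work-up releases the C9 enone and the C6 hydroxyl with no stereocentre changed.

Step 11
Reactants: 19 enone diol; 20 isovaleryl chloride
Product: 21 C6 mono-isovalerate of 19 (C1–OH free)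
Conditions: 20 (1.05 equiv), Me2SnCl2 (5 mol %), K2CO3, THF, 0 °C → rt
Reagents that add atoms: none
Why: tin-catalysed regioselective monoacylation of a cis-1,2-diol (stannylene acetal activation) should esterify the equatorial C6 oxygen rather than the axial, neopentylic C1 oxygen next to the quaternary oxirane carbon, and leaves the tertiary alcohol alone; no stereocentre changes.

Step 12
Reactants: 21 C6 mono-isovalerate
Product: 22 CNP0292003.1
Conditions: Dess–Martin periodinane, NaHCO3, CH2Cl2, 0 °C → rt
Reagents that add atoms: none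
Why: Dess–Martin oxidation of the one remaining secondary alcohol under bicarbonate buffering should give the C1 ketone without acyl migration, the tertiary allylic alcohol cannot be oxidised, and the C6 centre, now α to the ketone, already holds its ester equatorial and trans to the side chain.

**Compound list**

1 | (S)-(+)-carvone, (5S)-2-methyl-5-(prop-1-en-2-yl)cyclohex-2-en-1-one | CC1=CC[C@@H](CC1=O)C(C)=C | starting material
2 | (1S,4S,6S)-1-methyl-4-(prop-1-en-2-yl)-7-oxabicyclo[4.1.0]heptan-2-one (oxirane trans to isopropenyl) | C1C(=O)[C@@]2(C)O[C@H]2C[C@@H]1C(C)=C | intermediate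
3 | methoxy hydroperoxide, (1S,4S,6S)-4-(1-hydroperoxy-1-methoxyethyl)-1-methyl-7-oxabicyclo[4.1.0]heptan-2-one (both epimers at the peroxy carbon) | C1C(=O)[C@@]2(C)O[C@H]2C[C@@H]1C(C)(OC)OO | intermediate
4 | (1S,6S)-1-methyl-7-oxabicyclo[4.1.0]hept-3-en-2-one | O=C1C=CC[C@@H]2O[C@]12C | intermediate
5 | cis-epoxy alcohol, 1-methyl-7-oxabicyclo[4.1.0]hept-3-en-2-ol (2-OH on the oxirane face) | O[C@@H]1C=CC[C@@H]2O[C@]12C | intermediate
6 | propargyl bromide (3-bromoprop-1-yne) | C#CCBr | starting material
7 | propargyl ether, 1-methyl-2-(prop-2-yn-1-yloxy)-7-oxabicyclo[4.1.0]hept-3-ene (ether O on the oxirane face) | C#CCO[C@@H]1C=CC[C@@H]2O[C@]12C | intermediate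
8 | allenyl ether, 1-methyl-2-(propa-1,2-dien-1-yloxy)-7-oxabicyclo[4.1.0]hept-3-ene (same configuration) | C=C=CO[C@@H]1C=CC[C@@H]2O[C@]12C | intermediate
9 | enal, 2-(1-methyl-7-oxabicyclo[4.1.0]hept-2-en-4-yl)prop-2-enal (C4 substituent on the oxirane face) | C1=C[C@@]2(C)O[C@H]2C[C@H]1C(=C)C=O | intermediate
10 | allylic alcohol, 2-(1-methyl-7-oxabicyclo[4.1.0]hept-2-en-4-yl)prop-2-en-1-ol | C1=C[C@@]2(C)O[C@H]2C[C@H]1C(=C)CO | intermediate
11 | epoxy alcohol, [(2S)-2-(1-methyl-7-oxabicyclo[4.1.0]hept-2-en-4-yl)oxiran-2-yl]methanol | C1=C[C@@]2(C)O[C@H]2C[C@H]1[C@]1(CO)CO1 | intermediate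
12 | triol, 4-[(2S)-2-(hydroxymethyl)oxiran-2-yl]-1-methyl-7-oxabicyclo[4.1.0]heptane-2,3-diol (both ring OH trans to the ring oxirane O) | O[C@@H]1[C@H](O)[C@@]2(C)O[C@H]2C[C@H]1[C@]1(CO)CO1 | intermediate
13 | hydroxy aldehyde, (2R)-2-(2,3-dihydroxy-1-methyl-7-oxabicyclo[4.1.0]heptan-4-yl)oxirane-2-carbaldehyde | O[C@@H]1[C@H](O)[C@@]2(C)O[C@H]2C[C@H]1[C@]1(C=O)CO1 | intermediate
14 | lactol, five-membered hemiacetal of 13 onto the 3-OH (O6), both anomers | O1[C@@H]2[C@H](O)[C@@]3(C)O[C@H]3C[C@H]2[C@]4(C1O)CO4 | intermediate
15 | spiro-epoxy γ-lactone, C9 acid lactonised onto O6 (trans-fused), oxirane spiro at the lactone α-carbon, C1–OH free | O1[C@@H]2[C@H](O)[C@@]3(C)O[C@H]3C[C@H]2[C@]4(C1=O)CO4 | intermediate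
16 | 2-methylbut-3-yn-2-ol | CC(C)(O)C#C | starting material
17 | (E)-2-methyl-4-(tributylstannyl)but-3-en-2-ol | CCCC[Sn](CCCC)(CCCC)/C=C/C(C)(C)O | intermediate
18 | lithium (E)-4-lithio-2-methylbut-3-en-2-olate | [Li]/C=C/C(C)(C)O[Li] | intermediate
19 | enone diol, (E)-1-[(2R)-2-(2,3-dihydroxy-1-methyl-7-oxabicyclo[4.1.0]heptan-4-yl)oxiran-2-yl]-4-hydroxy-4-methylpent-2-en-1-one | O[C@@H]1[C@H](O)[C@@]2(C)O[C@H]2C[C@H]1[C@]1(C(=O)/C=C/C(C)(C)O)CO1 | intermediate
20 | isovaleryl chloride (3-methylbutanoyl chloride) | CC(C)CC(Cl)=O | starting material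
21 | C6 mono-isovalerate of 19, C1–OH free | CC(C)CC(=O)O[C@@H]1[C@H](O)[C@@]2(C)O[C@H]2C[C@H]1[C@]1(C(=O)/C=C/C(C)(C)O)CO1 | intermediate
22 | CNP0292003.1 | CC(C)CC(=O)O[C@@H]1C(=O)[C@@]2(C)O[C@H]2C[C@H]1[C@]1(C(=O)/C=C/C(C)(C)O)CO1 | target

**Count and risks**

Total step count: 12. Longest linear sequence: 11 steps (steps 1–8 and 10–12, from 1); step 9 prepares the side-chain reagent.

Steps most likely to fail:

Step 5. What may go wrong: base-induced elimination or aromatisation of the oxirane-bearing ring during the propargyl-to-allenyl isomerisation, or migration of the exocyclic double bond into conjugation (loss of the C5 stereocentre) and polymerisation of the enal before it is reduced. Fallback (ortho ester Johnson–Claisen; sets out from 5, comes back at 10): 5 is heated with trimethyl 3-(phenylselanyl)orthopropanoate and a catalytic hindered carboxylic acid (2,4,6-trimethylbenzoic acid, PhMe, 110 °C). The mixed ketene acetal should rearrange by the same suprafacial [3,3] shift to methyl 2-(1-methyl-7-oxabicyclo[4.1.0]hept-2-en-4-yl)-3-(phenylselanyl)propanoate F1 (both α-epimers, of no consequence). Oxidation (H2O2, NaHCO3, THF, 0 °C) and selenoxide syn-elimination should give methyl 2-(1-methyl-7-oxabicyclo[4.1.0]hept-2-en-4-yl)prop-2-enoate F2, and DIBAL-H (CH2Cl2, −78 °C) reduces the ester to 10.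

Step 10. What may go wrong: collapse of the adduct before the quench followed by a second addition to the enone, or attack of the organolithium on an oxirane. Fallback (Weinreb amide; sets out from 15, comes back at 19): 15 is opened with MeNH(OMe)·HCl and i-PrMgCl (THF, −20 °C) to the N-methoxy-N-methyl amide of the dihydroxy epoxy acid F3. Its chelated adduct with 18 (excess, THF, −78 °C) cannot add twice and should give 19 on work-up.

Step 11. What may go wrong: acylation of the wrong secondary hydroxyl, or migration of the acyl group from O6 to O1 before the oxidation. Fallback (differentiation at the lactone stage; sets out from 15, comes back at 21): the only free hydroxyl of 15 is silylated (TESOTf, 2,6-lutidine, CH2Cl2, −78 °C) to the C1 triethylsilyl ether of the lactone F4. Addition of 18 as in step 10 should give the enone with free C6–OH and C1–OTES F5. Acylation with 20 (pyridine, DMAP, CH2Cl2, 0 °C) gives the C6 isovalerate C1 silyl ether F6, and buffered HF·pyridine (THF, 0 °C) removes the silyl group to give 21.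

**Further compounds**

F1 | step 5 | methyl 2-(1-methyl-7-oxabicyclo[4.1.0]hept-2-en-4-yl)-3-(phenylselanyl)propanoate | C1=C[C@@]2(C)O[C@H]2C[C@H]1C(C[Se]c1ccccc1)C(=O)OC
F2 | step 5 | methyl 2-(1-methyl-7-oxabicyclo[4.1.0]hept-2-en-4-yl)prop-2-enoate | C1=C[C@@]2(C)O[C@H]2C[C@H]1C(=C)C(=O)OC
F3 | step 10 | (2R)-2-(2,3-dihydroxy-1-methyl-7-oxabicyclo[4.1.0]heptan-4-yl)-N-methoxy-N-methyloxirane-2-carboxamide | O[C@@H]1[C@H](O)[C@@]2(C)O[C@H]2C[C@H]1[C@]1(C(=O)N(C)OC)CO1
F4 | step 11 | C1 triethylsilyl ether of lactone 15 | O1[C@@H]2[C@H](O[Si](CC)(CC)CC)[C@@]3(C)O[C@H]3C[C@H]2[C@]4(C1=O)CO4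
F5 | step 11 | enone with free C6–OH and C1–OTES | O[C@@H]1[C@H](O[Si](CC)(CC)CC)[C@@]2(C)O[C@H]2C[C@H]1[C@]1(C(=O)/C=C/C(C)(C)O)CO1
F6 | step 11 | C6 isovalerate C1 triethylsilyl ether | CC(C)CC(=O)O[C@@H]1[C@H](O[Si](CC)(CC)CC)[C@@]2(C)O[C@H]2C[C@H]1[C@]1(C(=O)/C=C/C(C)(C)O)CO1
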